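The six carbons C2–C7 and the methyl groups on C4 and C6 are taken from m-xylene. Everything rests on opening the 1,2-dioxane ring (C3, C4, C5, C6, O, O) at its C3–O and C6–O bonds: a [4+2] addition of singlet oxygen to a ring-locked s-cis diene closes this ring in one operation, sets C3 and C6, and fixes the C2 and C7 arms cis. The precursor is the acetonide of the enzymatic m-xylene cis-dihydrodiol, a 1,3-dimethylcyclohexa-1,3-diene whose dioxolane blocks one face. Cleavage of the C2–C7 bond, two Wittig reactions (C1; the aryl chain) and iodolactonisation at C4 of the surviving C4=C5 alkene finish the skeleton.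

Key step: step 6

Numbering used throughout (biogenetic): C1 lactone carbonyl, C2, C3 peroxy methine, C4 ring-fusion carbon with methyl and lactone oxygen, C5, C6 peroxy carbon with methyl and chain, C7 first chain carbon. The target is (3S,4S,6R) in this numbering.

Assumption: toluene dioxygenase is taken to oxidise m-xylene at the 4,5-bond with the same facial sense as toluene, giving the (1S,2R)-3,5-dimethyl diol.

Stereochemical bookkeeping: anti addition of oxygen to the (1S,2R) acetonide gives the C3 and C6 configurations of the target. C1 is not an arene carbon; it comes from the methoxymethylene ylide, so that C2 stays a ring carbon.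

Step 1
Reactants: 1 4-bromophenol
Product: 2 (4-bromophenoxy)(tert-butyl)dimethylsilane
Conditions: TBSCl, imidazole, DMF, 0 °C to rt
Reagents that add atoms: tert-butyldimethylsilyl chloride, CC(C)(C)[Si](C)(C)Cl
Why: Imidazole-promoted silylation masks the phenol so that it tolerates the Grignard and ylide chemistry that follows.

Step 2
Reactants: 2 (4-bromophenoxy)(tert-butyl)dimethylsilane; 3 1,8-dibromooctane
Product: 5 1-(8-bromooctyl)-4-(tert-butyldimethylsilyloxy)benzene, via aryl Grignard reagent 4 (not isolated)
Conditions: Mg, THF, reflux; then 3 (3 equiv), Li2CuCl4 (cat.), THF, −10 °C to rt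
Reagents that add atoms: none
Why: Copper-catalysed (Kochi) cross-coupling of an aryl Grignard reagent with a primary alkyl bromide, with excess dibromide to suppress double arylation.

Step 3
Reactants: 5 1-(8-bromooctyl)-4-(tert-butyldimethylsilyloxy)benzene
Product: 6 {8-[4-(tert-butyldimethylsilyloxy)phenyl]octyl}triphenylphosphonium bromide
Conditions: PPh3, MeCN, reflux
Reagents that add atoms: triphenylphosphine, c1ccc(P(c2ccccc2)c2ccccc2)cc1
Why: SN2 alkylation of triphenylphosphine by the primary bromide gives the phosphonium salt for the later Wittig reaction.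

Step 4
Reactants: 7 m-xylene; 8 dioxygen
Product: 9 (1S,2R)-3,5-dimethylcyclohexa-3,5-diene-1,2-diol
Conditions: E. coli JM109(pDTG601) whole cells (toluene dioxygenase), glucose, IPTG, air, pH 7, 30 °C, m-xylene fed as vapour
Reagents that add atoms: none
Why: Arene cis-dihydroxylation by a Rieske dioxygenase; the enzyme delivers both oxygen atoms to one face of the 4,5-bond and so sets both carbinol centres, as it does for toluene.

Step 5
Reactants: 9 (1S,2R)-3,5-dimethylcyclohexa-3,5-diene-1,2-diol; 10 2,2-dimethoxypropane
Product: 11 (3aR,7aS)-2,2,4,6-tetramethyl-3a,7a-dihydro-1,3-benzodioxole (acetonide of 9)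
Conditions: p-TsOH (cat.), acetone, 0 °C, short; Et3N quench; used promptly
Reagents that add atoms: none
Why: Acid-catalysed isopropylidene acetal formation on the cis-diol under brief, cold conditions that should avoid dehydration to dimethylphenols; the stereocentres are not touched.

Step 6
Reactants: 11 acetonide of the m-xylene cis-dihydrodiol; 8 dioxygen
Product: 12 anti endoperoxide acetonide (1,5-dimethyl-2,3-dioxabicyclo[2.2.2]oct-5-ene-7,8-diol acetonide)
Conditions: O2, tetraphenylporphyrin (cat.), visible light, CH2Cl2, −78 °C
Reagents that add atoms: none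
Why: Photosensitised singlet oxygen should add suprafacially to the s-cis diene C3=C4–C5=C6 in a concerted [4+2] cycloaddition that forms C3–O and C6–O together. The closest known reaction type is the endoperoxidation of cyclohexa-1,3-dienes (ascaridole type), which is also established for acetonides of arene cis-dihydrodiols. The 1,2-dioxane ring is closed by cycloaddition, both ring bonds in one event, and appears as the peroxide bridge of a 2,3-dioxabicyclo[2.2.2]oct-5-ene. C3 and C6 are set by the face of attack, which should be the face opposite the dioxolane, so both are controlled by the enzymatically set C2 and C7 centres. The step needs facial selectivity and cycloaddition in preference to the ene reaction at the two allylic methyl groups; the cis-fused acetonide with its inward methyl blocks the syn face, and the fixed cisoid geometry lets the cycloaddition outrun hydrogen abstraction.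

Step 7
Reactants: 12 anti endoperoxide acetonide
Product: 13 1,5-dimethyl-2,3-dioxabicyclo[2.2.2]oct-5-ene-7,8-diol (cis-diol on the alkene side)
Conditions: TFA–H2O (9:1), 0 °C
Reagents that add atoms: none
Why: Acid hydrolysis of the isopropylidene acetal; both peroxide carbons are bridgeheads that can neither ionise nor be deprotonated, so the endoperoxide should survive.

Step 8
Reactants: 13 bicyclic endoperoxide diol
Product: 14 (3S,6R)-3,5-dimethyl-3,6-dihydro-1,2-dioxine-3,6-dicarbaldehyde (formyl groups cis)
Conditions: NaIO4 on silica gel, CH2Cl2, 0 °C to rt; filtered, dried and used at once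
Reagents that add atoms: none
Why: Malaprade glycol cleavage through the cyclic periodate ester of the rigid cis-diol breaks the C2–C7 bond and leaves C2 and C7 as cis formyl groups on the monocyclic dioxine; no stereocentre is touched and no base or water is present.

Step 9
Reactants: 14 cis-dialdehyde
Product: 15 cis-6-(2-methoxyvinyl)-3,5-dimethyl-3,6-dihydro-1,2-dioxine-3-carbaldehyde (E/Z mixture at the enol ether)
Conditions: MeOCH2PPh3Cl, KHMDS, THF, 0 °C; ylide (1.0 equiv) added slowly to 14, THF, −78 °C; pH 7 buffer quench at −78 °C
Reagents that add atoms: (methoxymethyl)triphenylphosphonium chloride, COC[P+](c1ccccc1)(c1ccccc1)c1ccccc1.[Cl-]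
Why: Wittig methoxymethylenation (one-carbon homologation): at −78 °C the ylide should add faster to the formyl group on the tertiary carbon C3 than to the neopentyl-type formyl group on the fully substituted C6, and faster than it deprotonates C3–H, so C1 is joined to C2 while the C7 aldehyde is kept; no stereocentre is touched.

Step 10
Reactants: 15 enol ether aldehyde; 6 side-chain phosphonium bromide
Product: 17 dioxine carrying the (Z)-9-aryl-non-1-enyl chain on C6 together with the methoxyvinyl group on C3, via chain ylide 16 (not isolated)
Conditions: 6, NaHMDS, THF, 0 °C; then 15, THF, −78 to 0 °C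
Reagents that add atoms: none
Why: Wittig olefination with a non-stabilised ylide; the C7 aldehyde has no α-hydrogen, the enol ether is base-stable, and the mainly Z geometry does not matter because the alkene is saturated in step 14.

Step 11
Reactants: 17 chain-bearing dioxine enol ether
Product: 19 dioxine acetic acid (C1 as CO2H), via homologated aldehyde 18 (not isolated)
Conditions: 1 M aq. HCl, THF, 0 °C to rt; then NaClO2, NaH2PO4, 2-methyl-2-butene, t-BuOH–H2O, 0 °C
Reagents that add atoms: water, O; sodium chlorite, [Na+].[O-]Cl=O
Why: Acid hydrolysis of the enol ether, which should be far faster than acid ionisation of the peroxide, followed in the same flask by Pinnick oxidation so that the β-peroxy aldehyde is never stored or exposed to base; 2-methyl-2-butene protects the alkenes from hypochlorous acid.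

Step 12
Reactants: 19 dioxine acetic acid
Product: 20 iodolactone (cis-fused peroxylactone, iodine on C5 trans to the lactone oxygen)
Conditions: I2, NaHCO3, MeCN, 0 °C, dark
Reagents that add atoms: iodine, II
Why: Iodolactonisation: the carboxylate opens the iodonium ion of the C4=C5 alkene by 5-exo attack at the tertiary carbon C4, and because it is tethered to C3 it can only give the cis-fused γ-lactone, which sets C4; the chain alkene has no nucleophile in reach.

Step 13
Reactants: 20 iodolactone
Product: 21 silyl-protected 7,8-didehydro (Z) plakortolide F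
Conditions: Bu3SnH (excess, about 0.5 M), Et3B, air, toluene, 0 °C
Reagents that add atoms: none
Why: Radical-chain deiodination with tin hydride: iodine abstraction is much faster than stannyl attack on the hindered O–O bond, and high hydride concentration at 0 °C should let hydrogen transfer to the C5 radical outrun its closure onto the neighbouring peroxide oxygen, which lies in the same six-membered ring and is poorly aligned; C5 ceases to be a stereocentre.

Step 14
Reactants: 21 silyl-protected didehydro lactone
Product: 22 plakortolide F tert-butyldimethylsilyl ether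
Conditions: KO2CN=NCO2K, AcOH, MeOH–CH2Cl2, 0 °C to rt, portionwise
Reagents that add atoms: none
Why: Diimide reduction (concerted syn transfer of H2) saturates the only remaining alkene without touching the O–O bond, the lactone or the silyl ether, which catalytic hydrogenation would not allow.

Step 15
Reactants: 22 plakortolide F tert-butyldimethylsilyl ether
Product: 23 plakortolide F
Conditions: TBAF, AcOH (1:1), THF, 0 °C
Reagents that add atoms: none
Why: Fluoride cleavage of the aryl silyl ether, buffered with acetic acid so that no base is free to eliminate the peroxide from the β-peroxy lactone.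

Compound list
1 | 4-bromophenol | Oc1ccc(Br)cc1 | starting material
2 | (4-bromophenoxy)(tert-butyl)dimethylsilane | CC(C)(C)[Si](C)(C)Oc1ccc(Br)cc1 | intermediate
3 | 1,8-dibromooctane | BrCCCCCCCCBr | starting material
4 | [4-(tert-butyldimethylsilyloxy)phenyl]magnesium bromide | CC(C)(C)[Si](C)(C)Oc1ccc([Mg]Br)cc1 | intermediate
5 | 1-(8-bromooctyl)-4-(tert-butyldimethylsilyloxy)benzene | CC(C)(C)[Si](C)(C)Oc1ccc(CCCCCCCCBr)cc1 | intermediate
6 | {8-[4-(tert-butyldimethylsilyloxy)phenyl]octyl}triphenylphosphonium bromide | CC(C)(C)[Si](C)(C)Oc1ccc(CCCCCCCC[P+](c2ccccc2)(c2ccccc2)c2ccccc2)cc1.[Br-] | intermediate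
7 | m-xylene | Cc1cccc(C)c1 | starting material
8 | dioxygen (used as singlet oxygen in step 6) | O=O | starting material
9 | (1S,2R)-3,5-dimethylcyclohexa-3,5-diene-1,2-diol | CC1=CC(C)=C[C@H](O)[C@@H]1O | intermediate
10 | 2,2-dimethoxypropane | COC(C)(C)OC | starting material
11 | (3aR,7aS)-2,2,4,6-tetramethyl-3a,7a-dihydro-1,3-benzodioxole | CC1=CC(C)=C[C@@H]2OC(C)(C)O[C@H]12 | intermediate
12 | 1,5-dimethyl-2,3-dioxabicyclo[2.2.2]oct-5-ene-7,8-diol acetonide; dioxolane anti to the O–O bridge; bridgeheads are C6 (methyl) and C3 (H) | C[C@]12OO[C@H](C(C)=C1)[C@@H]1OC(C)(C)O[C@H]21 | intermediate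
13 | 1,5-dimethyl-2,3-dioxabicyclo[2.2.2]oct-5-ene-7,8-diol; cis-diol, both OH on the side of the C=C bridge | C[C@]12OO[C@H](C(C)=C1)[C@H](O)[C@@H]2O | intermediate
14 | (3S,6R)-3,5-dimethyl-3,6-dihydro-1,2-dioxine-3,6-dicarbaldehyde; formyl groups cis (ring C3 is biogenetic C6, ring C6 is biogenetic C3) | C[C@]1(C=O)OO[C@@H](C=O)C(C)=C1 | intermediate
15 | cis-6-(2-methoxyvinyl)-3,5-dimethyl-3,6-dihydro-1,2-dioxine-3-carbaldehyde; ring centres as in 14; E/Z mixture at the enol ether | C[C@]1(C=O)OO[C@@H](C=COC)C(C)=C1 | intermediate
16 | {8-[4-(tert-butyldimethylsilyloxy)phenyl]octylidene}triphenylphosphorane | CC(C)(C)[Si](C)(C)Oc1ccc(CCCCCCCC=P(c2ccccc2)(c2ccccc2)c2ccccc2)cc1 | intermediate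
17 | cis-3-{(Z)-9-[4-(tert-butyldimethylsilyloxy)phenyl]non-1-enyl}-6-(2-methoxyvinyl)-3,5-dimethyl-3,6-dihydro-1,2-dioxine; ring centres as in 14 | C[C@]1(/C=C\CCCCCCCc2ccc(O[Si](C)(C)C(C)(C)C)cc2)OO[C@@H](C=COC)C(C)=C1 | intermediate
18 | 2-(cis-6-{(Z)-9-[4-(tert-butyldimethylsilyloxy)phenyl]non-1-enyl}-4,6-dimethyl-3,6-dihydro-1,2-dioxin-3-yl)acetaldehyde | C[C@]1(/C=C\CCCCCCCc2ccc(O[Si](C)(C)C(C)(C)C)cc2)OO[C@@H](CC=O)C(C)=C1 | intermediate
19 | 2-(cis-6-{(Z)-9-[4-(tert-butyldimethylsilyloxy)phenyl]non-1-enyl}-4,6-dimethyl-3,6-dihydro-1,2-dioxin-3-yl)acetic acid | C[C@]1(/C=C\CCCCCCCc2ccc(O[Si](C)(C)C(C)(C)C)cc2)OO[C@@H](CC(=O)O)C(C)=C1 | intermediate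
20 | 5-iodo derivative of 21; cis-fused γ-lactone on the 1,2-dioxane, iodine on C5 trans to the lactone oxygen on C4 | C[C@@]1(/C=C\CCCCCCCc2ccc(O[Si](C)(C)C(C)(C)C)cc2)[C@@H](I)[C@]2(C)OC(=O)C[C@@H]2OO1 | intermediate
21 | O-TBS plakortolide F with a Z double bond between C7 and C8 | C[C@@]1(/C=C\CCCCCCCc2ccc(O[Si](C)(C)C(C)(C)C)cc2)C[C@]2(C)OC(=O)C[C@@H]2OO1 | intermediate
22 | plakortolide F tert-butyldimethylsilyl ether | C[C@@]1(CCCCCCCCCc2ccc(O[Si](C)(C)C(C)(C)C)cc2)C[C@]2(C)OC(=O)C[C@@H]2OO1 | intermediate
23 | plakortolide F, (3R,4aS,7aS)-3-[9-(4-hydroxyphenyl)nonyl]-3,4a-dimethyltetrahydrofuro[3,2-c][1,2]dioxin-6-one | C[C@@]1(CCCCCCCCCc2ccc(O)cc2)C[C@]2(C)OC(=O)C[C@@H]2OO1 | target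

Total step count: 15. Longest linear sequence: 12 steps (steps 4 to 15, from m-xylene); the side chain takes 3 steps (1 to 3) and joins at step 10.

Steps most likely to fail

Step 9. The processes at risk are loss of site selectivity between the two formyl groups (olefination at C7 or at both) and base-induced Kornblum–DeLaMare opening of the O–O bond through removal of the activated C3–H. The fallback replaces the selective olefination by protecting-group differentiation. It sets out from dialdehyde 14: NaBH4 in MeOH at −20 °C should give the cis-bis(hydroxymethyl)dioxine F1. TBSCl and imidazole at −40 °C should silylate only the CH2OH on the tertiary carbon C3 and leave the neopentyl CH2OH on C6, giving the mono-silyl ether F2. Dess–Martin oxidation would give the C7 aldehyde F3, which has no α-hydrogen, and Wittig reaction with ylide 16 would give the chain-bearing silyl ether F4. CSA in MeOH at 0 °C should remove the alkyl silyl group and keep the aryl one, giving the primary alcohol F5. Dess–Martin oxidation to the C2 aldehyde F6 and methoxymethylenation with Ph3P=CHOMe at −78 °C, now without a competing formyl group, would return to the route at 17.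

Step 13. The processes at risk are closure of the C5 radical onto the adjacent peroxide oxygen (epoxide formation with O–O scission) and stannyl radical attack on the O–O bond. The fallback avoids halogen and radicals. It sets out from acid 19: diimide (KO2CN=NCO2K, AcOH) should reduce the disubstituted chain alkene in preference to the hindered trisubstituted ring alkene and give the saturated-chain dioxine acid F7. Catalytic TfOH in CH2Cl2 at 0 °C should then effect Markovnikov hydrolactonisation (protonation at C5, capture of the tertiary C4 cation by the tethered carboxyl group, cis fusion enforced by the tether). This comes back to the route at 22 and bypasses 20 and 21.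

Step 6. The processes at risk are ene hydroperoxidation at the two allylic methyl groups, addition on the acetonide face, and dimerisation of the diene before it is oxygenated. The fallback changes the mechanism: starting from 11, ground-state oxygen with catalytic tris(4-bromophenyl)aminium hexachloroantimonate in CH2Cl2 at −78 °C (radical-cation chain oxygenation of cisoid dienes) cannot give ene products and should deliver 12 directly. It makes no new compound (F0).

Further compounds
F1 | step 9 | cis-3,6-bis(hydroxymethyl)-3,5-dimethyl-3,6-dihydro-1,2-dioxine | C[C@]1(CO)OO[C@@H](CO)C(C)=C1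
F2 | step 9 | mono-TBS ether of F1 at the C2 oxygen (CH2OTBS on C3, free CH2OH on C6) | C[C@]1(CO)OO[C@@H](CO[Si](C)(C)C(C)(C)C)C(C)=C1
F3 | step 9 | C7 aldehyde with CH2OTBS on C3 | C[C@]1(C=O)OO[C@@H](CO[Si](C)(C)C(C)(C)C)C(C)=C1
F4 | step 9 | chain-bearing dioxine with CH2OTBS on C3 | C[C@]1(/C=C\CCCCCCCc2ccc(O[Si](C)(C)C(C)(C)C)cc2)OO[C@@H](CO[Si](C)(C)C(C)(C)C)C(C)=C1
F5 | step 9 | chain-bearing dioxine with CH2OH on C3 | C[C@]1(/C=C\CCCCCCCc2ccc(O[Si](C)(C)C(C)(C)C)cc2)OO[C@@H](CO)C(C)=C1
F6 | step 9 | chain-bearing dioxine C2 aldehyde | C[C@]1(/C=C\CCCCCCCc2ccc(O[Si](C)(C)C(C)(C)C)cc2)OO[C@@H](C=O)C(C)=C1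
F7 | step 13 | saturated-chain dioxine acetic acid | C[C@]1(CCCCCCCCCc2ccc(O[Si](C)(C)C(C)(C)C)cc2)OO[C@@H](CC(=O)O)C(C)=C1
F0 | step 6 | none | none
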